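**Retrosynthetic overview**
- The target is the procyanidin tetramer epicatechin-(4β→8)-epicatechin-(4β→8)-epicatechin-(4β→8)-catechin. Units 1, 3 and 4 (counted from the chain-start unit at the top) come with their C rings intact from (−)-epicatechin and (+)-catechin; only ring C of unit 2 is built.
- Last C–C disconnection: C4 (unit 1)–C8 (unit 2), a Lewis-acid Friedel–Crafts union with a 4-alkoxy-8-bromo-epicatechin electrophile.
- Key disconnection: ring C of unit 2 by a formal [4+2] (oxa-Povarov) annulation. An O-aryl oxocarbenium ion (ring A, O1, C2 with ring B) reacts with an (E)-enol ester whose C3=C4 sits on C8 of unit 3 of an epicatechin-(4β→8)-catechin dimer; C2–C3 and C4–C4a form together.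
- Enabling feature: in ring C of unit 2, O1–C2 is an aryl benzyl ether; ring A has a free CH at C4a ortho to O1; C2 carries the electron-rich ring B; C3 carries oxygen; C4 carries the 2,4,6-trioxygenated ring A (C8) of unit 3, which stabilises positive charge at C4.
- Ring order: C rings of units 1, 3, 4 preformed; bond unit 3–unit 4; ring C of unit 2 (step 13); bond unit 1–unit 2; global deprotection.

Key step: step 13

Remark (stereochemical model): the (S)-2-methoxy-2-phenylacetyl group is assumed to react through its extended ester conformer, in which the phenyl ring covers the face of the enol carbon that would lead to the 3S series; if the sense were found reversed, the (R)-acid would be used in step 10 with nothing else changed.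
Remark: compounds 15 and 17 are racemic at the acetal carbon (trigonal in step 13) and are drawn as N1-benzotriazolyl isomers.

**Step 1**
Reactants: 1 (−)-epicatechin
Product: 2 5,7,3',4'-tetra-O-benzyl-(−)-epicatechin
Conditions: BnBr (4.4 equiv), K2CO3, DMF, 0 °C to rt
Reagents that add atoms: benzyl bromide, BrCc1ccccc1
Why: Williamson ether synthesis in which K2CO3 deprotonates only the four phenols, so the secondary 3-OH and both stereocentres stay untouched.

**Step 2**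
Reactants: 2 5,7,3',4'-tetra-O-benzyl-(−)-epicatechin
Product: 3 3,5,7,3',4'-penta-O-benzyl-(−)-epicatechin
Conditions: NaH, BnBr, n-Bu4NI (cat.), DMF, 0 °C to rt
Reagents that add atoms: benzyl bromide, BrCc1ccccc1
Why: Williamson ether synthesis at the 3-alkoxide, safe for C2 because with all phenols capped no quinone-methide ring opening can occur.

**Step 3**
Reactants: 3 3,5,7,3',4'-penta-O-benzyl-(−)-epicatechin
Product: 4 3,5,7,3',4'-penta-O-benzyl-4β-(2-ethoxyethoxy)-(−)-epicatechin (2,3-cis-3,4-trans)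
Conditions: DDQ (2 equiv), 2-ethoxyethanol (5 equiv), CH2Cl2, rt
Reagents that add atoms: 2-ethoxyethanol, CCOCCO
Why: DDQ benzylic oxidation (hydride abstraction at C4 to a cation stabilised by the 5,7-dioxygenated ring A) with capture by the alcohol anti to the 3-benzyloxy group, which should set the 4β ether.

**Step 4**
Reactants: 4 3,5,7,3',4'-penta-O-benzyl-4β-(2-ethoxyethoxy)-(−)-epicatechin
Product: 5 8-bromo-3,5,7,3',4'-penta-O-benzyl-4β-(2-ethoxyethoxy)-(−)-epicatechin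
Conditions: NBS (1.05 equiv), CH2Cl2, −40 °C to rt
Reagents that add atoms: N-bromosuccinimide, O=C1CCC(=O)N1Br
Why: Electrophilic aromatic bromination, which in 5,7-di-O-benzyl flavans should go to C8 rather than C6; the bromine blocks self-condensation and is the handle for step 8.

**Step 5**
Reactants: 6 (+)-catechin
Product: 7 5,7,3',4'-tetra-O-benzyl-(+)-catechin
Conditions: BnBr (4.4 equiv), K2CO3, DMF, 0 °C to rt
Reagents that add atoms: benzyl bromide, BrCc1ccccc1
Why: Williamson ether synthesis selective for the phenols, as in step 1, with no stereocentre touched.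

**Step 6**
Reactants: 7 5,7,3',4'-tetra-O-benzyl-(+)-catechin
Product: 8 3,5,7,3',4'-penta-O-benzyl-(+)-catechin
Conditions: NaH, BnBr, n-Bu4NI (cat.), DMF, 0 °C to rt
Reagents that add atoms: benzyl bromide, BrCc1ccccc1
Why: Williamson ether synthesis at the 3-alkoxide, as in step 2.

**Step 7**
Reactants: 5 8-bromo-3,5,7,3',4'-penta-O-benzyl-4β-(2-ethoxyethoxy)-(−)-epicatechin; 8 3,5,7,3',4'-penta-O-benzyl-(+)-catechin (3 equiv)
Product: 9 deca-O-benzyl-8-bromo-epicatechin-(4β→8)-catechin (bromine on C8 of the epicatechin unit)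
Conditions: TMSOTf (0.1 equiv), 4 Å MS, CH2Cl2, −78 °C; Et3N quench
Reagents that add atoms: none
Why: Lewis-acid ionisation of the 4-alkoxy group gives the C4 cation, which undergoes Friedel–Crafts alkylation by C8 of the catechin nucleophile anti to the 3-benzyloxy group, so the new stereocentre should be 4β, while the 8-bromine stops the electrophile from adding to itself.

**Step 8**
Reactants: 9 deca-O-benzyl-8-bromo-epicatechin-(4β→8)-catechin; 10 (E)-1,2-bis(4,4,5,5-tetramethyl-1,3,2-dioxaborolan-2-yl)ethene (3 equiv)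
Product: 11 deca-O-benzyl-8-[(E)-2-(4,4,5,5-tetramethyl-1,3,2-dioxaborolan-2-yl)ethenyl]-epicatechin-(4β→8)-catechin
Conditions: Pd(OAc)2 (5 mol %), SPhos (10 mol %), K3PO4, toluene/H2O 10:1, 80 °C
Reagents that add atoms: none
Why: Suzuki–Miyaura coupling in which the bulky electron-rich biarylphosphine allows oxidative addition of the di-ortho-substituted bromide, the excess of diboryl alkene favours single coupling, and the (E) geometry is retained.

**Step 9**
Reactants: 11 deca-O-benzyl-8-[(E)-2-(pinacolboryl)ethenyl]-epicatechin-(4β→8)-catechin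
Product: 12 potassium (E)-trifluoro[2-(deca-O-benzyl-epicatechin-(4β→8)-catechin-8-yl)ethenyl]borate
Conditions: KHF2 (aq.), MeOH/THF, rt
Reagents that add atoms: potassium hydrogen difluoride, F.[F-].[K+]
Why: Standard exchange of a pinacol boronate for the trifluoroborate, the boron partner suited to the copper coupling of step 10, with the alkene geometry untouched.

**Step 10**
Reactants: 12 potassium (E)-trifluoro[2-(deca-O-benzyl-epicatechin-(4β→8)-catechin-8-yl)ethenyl]borate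
Product: 13 (E)-2-(deca-O-benzyl-epicatechin-(4β→8)-catechin-8-yl)ethenyl (S)-2-methoxy-2-phenylacetate
Conditions: (S)-2-methoxy-2-phenylacetic acid (2 equiv), CuBr (10 mol %), DMAP (0.2 equiv), 4 Å MS, O2 (1 atm), CH2Cl2, rt
Reagents that add atoms: (S)-2-methoxy-2-phenylacetic acid, CO[C@H](C(=O)O)c1ccccc1
Why: Chan–Lam-type copper-catalysed oxidative C–O coupling of an alkenyl trifluoroborate with a carboxylic acid, which should retain the (E) geometry and is too mild to racemise the α-alkoxy acid.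

**Step 11**
Reactants: 14 3,4-bis(benzyloxy)benzaldehyde
Product: 15 1-{chloro[3,4-bis(benzyloxy)phenyl]methyl}-1H-benzotriazole (racemic)
Conditions: 1H-benzotriazole (1 equiv), SOCl2 (1.2 equiv), toluene, rt; used crude
Reagents that add atoms: 1H-benzotriazole, c1ccc2[nH]nnc2c1; thionyl chloride, O=S(Cl)Cl
Why: Addition of benzotriazole to the aldehyde gives the hemiaminal, whose hydroxyl is exchanged for chloride by SOCl2 (benzotriazole-mediated α-chloroalkylation).

**Step 12**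
Reactants: 15 1-{chloro[3,4-bis(benzyloxy)phenyl]methyl}-1H-benzotriazole; 16 3,5-bis(benzyloxy)phenol
Product: 17 1-{[3,5-bis(benzyloxy)phenoxy][3,4-bis(benzyloxy)phenyl]methyl}-1H-benzotriazole (racemic)
Conditions: K2CO3, DMF, 0 °C to rt
Reagents that add atoms: none
Why: Williamson-type O-alkylation of the phenoxide by the readily ionised α-chloroalkyl benzotriazole, giving a stable N,O-acetal from which benzotriazole, not aryloxide, is expected to leave.

**Step 13**
Reactants: 17 1-{[3,5-bis(benzyloxy)phenoxy][3,4-bis(benzyloxy)phenyl]methyl}-1H-benzotriazole (1.3 equiv, added slowly); 13 (E)-2-(deca-O-benzyl-epicatechin-(4β→8)-catechin-8-yl)ethenyl (S)-2-methoxy-2-phenylacetate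
Product: 20 tetradeca-O-benzyl-epicatechin-(4β→8)-epicatechin-(4β→8)-catechin 3-O-[(S)-2-methoxy-2-phenylacetate] (ester on the top unit; units 2 to 4 of the target), via O-aryl oxocarbenium triflate 18 (not isolated), via benzylic cation triflate 19 (not isolated)
Conditions: TMSOTf (0.5 equiv), 4 Å MS, CH2Cl2, −78 to −40 °C; Et3N quench
Reagents that add atoms: none
Why: Proposed new method: TMSOTf silylates the benzotriazole of 17 so that it leaves and the (E)-O-aryl oxocarbenium ion 18 results, a cationic 2-oxadiene (C4a=C8a–O1=C2 of the future unit 2) that is attacked at C2 by the enol carbon C3 of 13 and then closes from C4 onto the free ortho carbon C4a of the phloroglucinol-type ring A, either in one asynchronous inverse-demand [4+2] event or by way of cation 19; the closest known reaction type is the oxa-Povarov reaction of O-aryl oxocarbenium ions with styrenes, which has not been shown with a β-acyloxystyrene or under auxiliary control. Ring C of unit 2 is thus closed by a formal [4+2] cycloaddition, whose stepwise limit is a Prins-type addition followed by a 6-exo-trig Friedel–Crafts alkylation of ring A by the quinone-methide-like cation. Regioselectivity is secured by the 2,4,6-trioxygenated ring A of unit 3 on C4, which stabilises positive charge at C4 far better than the electron-poor acyloxy group could at C3, and chemoselectivity by the enol double bond being the most nucleophilic π site at low temperature. The 2,3-cis relation should follow from the endo position of the acyloxy group next to the cationic O1=C2 unit together with the exo position forced on the bulky aryl group by the peri 5-benzyloxy group, and the 3,4-trans relation from the (E) geometry in the concerted limit or from anti opening of the acyloxy-bridged (dioxolanylium) form of 19 in the stepwise limit. The absolute sense is set at C3 by the (S)-2-methoxy-2-phenylacetyl group, whose phenyl ring covers one face of the enol double bond so that 18 adds to the open face, C2 and C4 then following from the cis and trans relations to give the (2R,3R)-2,3-cis-3,4-trans (4β) array of an epicatechin extension unit.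

**Step 14**
Reactants: 20 tetradeca-O-benzyl trimer 3-O-[(S)-2-methoxy-2-phenylacetate]; 5 8-bromo-3,5,7,3',4'-penta-O-benzyl-4β-(2-ethoxyethoxy)-(−)-epicatechin (1.2 equiv)
Product: 21 8-bromo-nonadeca-O-benzyl-epicatechin-(4β→8)-epicatechin-(4β→8)-epicatechin-(4β→8)-catechin 3-O-[(S)-2-methoxy-2-phenylacetate] (bromine on C8 of unit 1; ester on O3 of unit 2)
Conditions: TMSOTf (0.2 equiv), 4 Å MS, CH2Cl2, −78 °C; Et3N quench
Reagents that add atoms: none
Why: Friedel–Crafts alkylation as in step 7, in which C8 of the top unit of 20 (between O1 and the 7-benzyloxy group) is the most reactive free arene position, attack anti to the 3-benzyloxy group of the cation should set 4β, and the 8-bromine of 5 prevents further chain growth.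

**Step 15**
Reactants: 21 8-bromo-nonadeca-O-benzyl tetramer 3-O-[(S)-2-methoxy-2-phenylacetate]
Product: 22 8-bromo-nonadeca-O-benzyl-epicatechin-(4β→8)-epicatechin-(4β→8)-epicatechin-(4β→8)-catechin (bromine on C8 of unit 1; free 3-OH on unit 2 only)
Conditions: K2CO3 (0.2 equiv), MeOH/THF, rt to 40 °C
Reagents that add atoms: none
Why: Base-catalysed transesterification removes the activated α-alkoxy ester (the auxiliary) without touching benzyl ethers, the aryl bromide or any stereocentre.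

**Step 16**
Reactants: 22 8-bromo-nonadeca-O-benzyl tetramer with free 3-OH on unit 2
Product: 23 epicatechin-(4β→8)-epicatechin-(4β→8)-epicatechin-(4β→8)-catechin (the target tetramer)
Conditions: H2 (1 atm), Pd(OH)2/C, Et3N (2 equiv), THF/MeOH/H2O, rt; Sephadex LH-20
Reagents that add atoms: none
Why: Hydrogenolysis should cleave the nineteen benzyl ethers and the C8–Br bond in one operation, with Et3N buffering the HBr so that the acid-labile interflavan bonds and the C-ring benzylic ethers survive.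

**Compound list**
1 | (−)-epicatechin | Oc1cc(O)c2c(c1)O[C@H](c1ccc(O)c(O)c1)[C@H](O)C2 | starting material
2 | 5,7,3',4'-tetra-O-benzyl-(−)-epicatechin | O(Cc3ccccc3)c1cc(OCc3ccccc3)c2c(c1)O[C@H](c1ccc(OCc3ccccc3)c(OCc3ccccc3)c1)[C@H](O)C2 | intermediate
3 | 3,5,7,3',4'-penta-O-benzyl-(−)-epicatechin | O(Cc3ccccc3)c1cc(OCc3ccccc3)c2c(c1)O[C@H](c1ccc(OCc3ccccc3)c(OCc3ccccc3)c1)[C@H](OCc3ccccc3)C2 | intermediate
4 | 3,5,7,3',4'-penta-O-benzyl-4β-(2-ethoxyethoxy)-(−)-epicatechin | O(Cc3ccccc3)c1cc(OCc3ccccc3)c2c(c1)O[C@H](c1ccc(OCc3ccccc3)c(OCc3ccccc3)c1)[C@H](OCc3ccccc3)[C@H]2OCCOCC | intermediate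
5 | 8-bromo-3,5,7,3',4'-penta-O-benzyl-4β-(2-ethoxyethoxy)-(−)-epicatechin | O(Cc3ccccc3)c1cc(OCc3ccccc3)c2c(c1Br)O[C@H](c1ccc(OCc3ccccc3)c(OCc3ccccc3)c1)[C@H](OCc3ccccc3)[C@H]2OCCOCC | intermediate
6 | (+)-catechin | Oc1cc(O)c2c(c1)O[C@H](c1ccc(O)c(O)c1)[C@@H](O)C2 | starting material
7 | 5,7,3',4'-tetra-O-benzyl-(+)-catechin | O(Cc3ccccc3)c1cc(OCc3ccccc3)c2c(c1)O[C@H](c1ccc(OCc3ccccc3)c(OCc3ccccc3)c1)[C@@H](O)C2 | intermediate
8 | 3,5,7,3',4'-penta-O-benzyl-(+)-catechin | O(Cc3ccccc3)c1cc(OCc3ccccc3)c2c(c1)O[C@H](c1ccc(OCc3ccccc3)c(OCc3ccccc3)c1)[C@@H](OCc3ccccc3)C2 | intermediate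
9 | deca-O-benzyl-8-bromo-epicatechin-(4β→8)-catechin | Brc1c(OCc3ccccc3)cc(OCc3ccccc3)c2c1O[C@H](c1ccc(OCc3ccccc3)c(OCc3ccccc3)c1)[C@H](OCc3ccccc3)[C@H]2c1c(OCc3ccccc3)cc(OCc3ccccc3)c2c1O[C@H](c1ccc(OCc3ccccc3)c(OCc3ccccc3)c1)[C@@H](OCc3ccccc3)C2 | intermediate
10 | (E)-1,2-bis(4,4,5,5-tetramethyl-1,3,2-dioxaborolan-2-yl)ethene | CC1(C)OB(OC1(C)C)/C=C/B1OC(C)(C)C(C)(C)O1 | starting material
11 | deca-O-benzyl-8-[(E)-2-(pinacolboryl)ethenyl]-epicatechin-(4β→8)-catechin | CC1(C)OB(OC1(C)C)/C=C/c1c(OCc3ccccc3)cc(OCc3ccccc3)c2c1O[C@H](c1ccc(OCc3ccccc3)c(OCc3ccccc3)c1)[C@H](OCc3ccccc3)[C@H]2c1c(OCc3ccccc3)cc(OCc3ccccc3)c2c1O[C@H](c1ccc(OCc3ccccc3)c(OCc3ccccc3)c1)[C@@H](OCc3ccccc3)C2 | intermediate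
12 | potassium (E)-trifluoro[2-(deca-O-benzyl-epicatechin-(4β→8)-catechin-8-yl)ethenyl]borate | [K+].F[B-](F)(F)/C=C/c1c(OCc3ccccc3)cc(OCc3ccccc3)c2c1O[C@H](c1ccc(OCc3ccccc3)c(OCc3ccccc3)c1)[C@H](OCc3ccccc3)[C@H]2c1c(OCc3ccccc3)cc(OCc3ccccc3)c2c1O[C@H](c1ccc(OCc3ccccc3)c(OCc3ccccc3)c1)[C@@H](OCc3ccccc3)C2 | intermediate
13 | (E)-2-(deca-O-benzyl-epicatechin-(4β→8)-catechin-8-yl)ethenyl (S)-2-methoxy-2-phenylacetate | CO[C@@H](c1ccccc1)C(=O)O/C=C/c1c(OCc3ccccc3)cc(OCc3ccccc3)c2c1O[C@H](c1ccc(OCc3ccccc3)c(OCc3ccccc3)c1)[C@H](OCc3ccccc3)[C@H]2c1c(OCc3ccccc3)cc(OCc3ccccc3)c2c1O[C@H](c1ccc(OCc3ccccc3)c(OCc3ccccc3)c1)[C@@H](OCc3ccccc3)C2 | intermediate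
14 | 3,4-bis(benzyloxy)benzaldehyde | O=Cc1ccc(OCc2ccccc2)c(OCc2ccccc2)c1 | starting material
15 | 1-{chloro[3,4-bis(benzyloxy)phenyl]methyl}-1H-benzotriazole (racemic) | ClC(n1nnc2ccccc21)c1ccc(OCc2ccccc2)c(OCc2ccccc2)c1 | intermediate
16 | 3,5-bis(benzyloxy)phenol | Oc1cc(OCc2ccccc2)cc(OCc2ccccc2)c1 | starting material
17 | 1-{[3,5-bis(benzyloxy)phenoxy][3,4-bis(benzyloxy)phenyl]methyl}-1H-benzotriazole (racemic) | c1ccc2c(c1)nnn2C(Oc1cc(OCc3ccccc3)cc(OCc3ccccc3)c1)c1ccc(OCc3ccccc3)c(OCc3ccccc3)c1 | intermediate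
18 | O-[3,5-bis(benzyloxy)phenyl] 3,4-bis(benzyloxy)benzylidene oxocarbenium triflate | C(=[O+]c1cc(OCc3ccccc3)cc(OCc3ccccc3)c1)c1ccc(OCc3ccccc3)c(OCc3ccccc3)c1.[O-]S(=O)(=O)C(F)(F)F | intermediate
19 | benzylic cation (C4 of unit 2) after C2–C3 bond formation, triflate | c1c(OCc3ccccc3)cc(OCc3ccccc3)cc1O[C@H](c1ccc(OCc3ccccc3)c(OCc3ccccc3)c1)[C@H](OC(=O)[C@@H](OC)c1ccccc1)[CH+]c1c(OCc3ccccc3)cc(OCc3ccccc3)c2c1O[C@H](c1ccc(OCc3ccccc3)c(OCc3ccccc3)c1)[C@H](OCc3ccccc3)[C@H]2c1c(OCc3ccccc3)cc(OCc3ccccc3)c2c1O[C@H](c1ccc(OCc3ccccc3)c(OCc3ccccc3)c1)[C@@H](OCc3ccccc3)C2.[O-]S(=O)(=O)C(F)(F)F | intermediate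
20 | tetradeca-O-benzyl-epicatechin-(4β→8)-epicatechin-(4β→8)-catechin 3-O-[(S)-2-methoxy-2-phenylacetate] (ester on the top unit) | c1c(OCc3ccccc3)cc(OCc3ccccc3)c2c1O[C@H](c1ccc(OCc3ccccc3)c(OCc3ccccc3)c1)[C@H](OC(=O)[C@@H](OC)c1ccccc1)[C@H]2c1c(OCc3ccccc3)cc(OCc3ccccc3)c2c1O[C@H](c1ccc(OCc3ccccc3)c(OCc3ccccc3)c1)[C@H](OCc3ccccc3)[C@H]2c1c(OCc3ccccc3)cc(OCc3ccccc3)c2c1O[C@H](c1ccc(OCc3ccccc3)c(OCc3ccccc3)c1)[C@@H](OCc3ccccc3)C2 | intermediate
21 | 8-bromo-nonadeca-O-benzyl-epicatechin-(4β→8)-epicatechin-(4β→8)-epicatechin-(4β→8)-catechin 3-O-[(S)-2-methoxy-2-phenylacetate] (bromine on C8 of unit 1; ester on O3 of unit 2) | O(Cc3ccccc3)c1cc(OCc3ccccc3)c2c(c1Br)O[C@H](c1ccc(OCc3ccccc3)c(OCc3ccccc3)c1)[C@H](OCc3ccccc3)[C@H]2c1c(OCc3ccccc3)cc(OCc3ccccc3)c2c1O[C@H](c1ccc(OCc3ccccc3)c(OCc3ccccc3)c1)[C@H](OC(=O)[C@@H](OC)c1ccccc1)[C@H]2c1c(OCc3ccccc3)cc(OCc3ccccc3)c2c1O[C@H](c1ccc(OCc3ccccc3)c(OCc3ccccc3)c1)[C@H](OCc3ccccc3)[C@H]2c1c(OCc3ccccc3)cc(OCc3ccccc3)c2c1O[C@H](c1ccc(OCc3ccccc3)c(OCc3ccccc3)c1)[C@@H](OCc3ccccc3)C2 | intermediate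
22 | 8-bromo-nonadeca-O-benzyl-epicatechin-(4β→8)-epicatechin-(4β→8)-epicatechin-(4β→8)-catechin (bromine on C8 of unit 1; free 3-OH on unit 2 only) | O(Cc3ccccc3)c1cc(OCc3ccccc3)c2c(c1Br)O[C@H](c1ccc(OCc3ccccc3)c(OCc3ccccc3)c1)[C@H](OCc3ccccc3)[C@H]2c1c(OCc3ccccc3)cc(OCc3ccccc3)c2c1O[C@H](c1ccc(OCc3ccccc3)c(OCc3ccccc3)c1)[C@H](O)[C@H]2c1c(OCc3ccccc3)cc(OCc3ccccc3)c2c1O[C@H](c1ccc(OCc3ccccc3)c(OCc3ccccc3)c1)[C@H](OCc3ccccc3)[C@H]2c1c(OCc3ccccc3)cc(OCc3ccccc3)c2c1O[C@H](c1ccc(OCc3ccccc3)c(OCc3ccccc3)c1)[C@@H](OCc3ccccc3)C2 | intermediate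
23 | epicatechin-(4β→8)-epicatechin-(4β→8)-epicatechin-(4β→8)-catechin (the target tetramer) | Oc1cc(O)c2c(c1)O[C@H](c1ccc(O)c(O)c1)[C@H](O)[C@H]2c1c(O)cc(O)c2c1O[C@H](c1ccc(O)c(O)c1)[C@H](O)[C@H]2c1c(O)cc(O)c2c1O[C@H](c1ccc(O)c(O)c1)[C@H](O)[C@H]2c1c(O)cc(O)c2c1O[C@H](c1ccc(O)c(O)c1)[C@@H](O)C2 | target

**Summary**
Total step count: 16. Longest linear sequence: 12 steps (1, 2, 3, 4, 7, 8, 9, 10, 13, 14, 15, 16).

**Steps most likely to fail**

Step 13 (proposed new method). What may go wrong: insufficient facial discrimination by the acyl auxiliary, leakage through the exo-acyloxy transition state into the 2,3-trans series, ionisation of 17 with loss of aryloxide instead of benzotriazole, or Friedel–Crafts capture of 18 by free C6 positions. The fallback uses only known chemistry and builds the chain from chiral-pool units by iterated Lewis-acid Friedel–Crafts condensation. It sets out from 4 and 8: 4 is condensed with an excess of 8 (TMSOTf, CH2Cl2, −78 °C) to give deca-O-benzyl-epicatechin-(4β→8)-catechin F1. An excess of F1 is condensed with 4 in the same way to give pentadeca-O-benzyl-epicatechin-(4β→8)-epicatechin-(4β→8)-catechin F2. An excess of F2 with 4 gives icosa-O-benzyl-epicatechin-(4β→8)-epicatechin-(4β→8)-epicatechin-(4β→8)-catechin F3, and hydrogenolysis of F3 (H2, Pd(OH)2/C, THF/MeOH/H2O) comes back to the route at 23.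

Step 14. What may go wrong: poor site selectivity among the free arene positions of 20 (C8 against C6 of the top unit, C6 of the lower units) and double alkylation. The fallback makes the unit 1–unit 2 bond on the small phenol before the annulation, where regioisomers are separated easily. It sets out from 5 and 16: condensation of 5 with an excess of 16 (TMSOTf, CH2Cl2, −78 °C) and chromatographic removal of the para isomer give 8-bromo-3,5,7,3',4'-penta-O-benzyl-4β-[2-hydroxy-4,6-bis(benzyloxy)phenyl]epicatechin F4. O-alkylation of F4 with 15 (K2CO3, DMF) gives the benzotriazolyl N,O-acetal of that phenol F5, and annulation of F5 with 13 under the conditions of step 13 comes back to the route at 21.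

Step 8. What may go wrong: slow oxidative addition at the di-ortho-substituted electron-rich bromide, double coupling to the stilbene, or protodeboronation of the product. The fallback avoids palladium and sets out from 9: bromine–lithium exchange (n-BuLi, THF, −78 °C) and formylation with DMF give deca-O-benzyl-8-formyl-epicatechin-(4β→8)-catechin F6. Boron–Wittig olefination of F6 with bis(pinacolboryl)methane and LiTMP (THF, −78 °C to rt), which is (E)-selective for aryl aldehydes, comes back to the route at 11.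

**Further compounds**
F1 | step 13 | deca-O-benzyl-epicatechin-(4β→8)-catechin | c1c(OCc3ccccc3)cc(OCc3ccccc3)c2c1O[C@H](c1ccc(OCc3ccccc3)c(OCc3ccccc3)c1)[C@H](OCc3ccccc3)[C@H]2c1c(OCc3ccccc3)cc(OCc3ccccc3)c2c1O[C@H](c1ccc(OCc3ccccc3)c(OCc3ccccc3)c1)[C@@H](OCc3ccccc3)C2
F2 | step 13 | pentadeca-O-benzyl-epicatechin-(4β→8)-epicatechin-(4β→8)-catechin | c1c(OCc3ccccc3)cc(OCc3ccccc3)c2c1O[C@H](c1ccc(OCc3ccccc3)c(OCc3ccccc3)c1)[C@H](OCc3ccccc3)[C@H]2c1c(OCc3ccccc3)cc(OCc3ccccc3)c2c1O[C@H](c1ccc(OCc3ccccc3)c(OCc3ccccc3)c1)[C@H](OCc3ccccc3)[C@H]2c1c(OCc3ccccc3)cc(OCc3ccccc3)c2c1O[C@H](c1ccc(OCc3ccccc3)c(OCc3ccccc3)c1)[C@@H](OCc3ccccc3)C2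
F3 | step 13 | icosa-O-benzyl-epicatechin-(4β→8)-epicatechin-(4β→8)-epicatechin-(4β→8)-catechin | c1c(OCc3ccccc3)cc(OCc3ccccc3)c2c1O[C@H](c1ccc(OCc3ccccc3)c(OCc3ccccc3)c1)[C@H](OCc3ccccc3)[C@H]2c1c(OCc3ccccc3)cc(OCc3ccccc3)c2c1O[C@H](c1ccc(OCc3ccccc3)c(OCc3ccccc3)c1)[C@H](OCc3ccccc3)[C@H]2c1c(OCc3ccccc3)cc(OCc3ccccc3)c2c1O[C@H](c1ccc(OCc3ccccc3)c(OCc3ccccc3)c1)[C@H](OCc3ccccc3)[C@H]2c1c(OCc3ccccc3)cc(OCc3ccccc3)c2c1O[C@H](c1ccc(OCc3ccccc3)c(OCc3ccccc3)c1)[C@@H](OCc3ccccc3)C2
F4 | step 14 | 8-bromo-3,5,7,3',4'-penta-O-benzyl-4β-[2-hydroxy-4,6-bis(benzyloxy)phenyl]epicatechin | O(Cc3ccccc3)c1cc(OCc3ccccc3)c2c(c1Br)O[C@H](c1ccc(OCc3ccccc3)c(OCc3ccccc3)c1)[C@H](OCc3ccccc3)[C@H]2c1c(OCc3ccccc3)cc(OCc3ccccc3)cc1O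
F5 | step 14 | 1-{[2-(8-bromo-penta-O-benzyl-epicatechin-4β-yl)-3,5-bis(benzyloxy)phenoxy][3,4-bis(benzyloxy)phenyl]methyl}-1H-benzotriazole | O(Cc3ccccc3)c1cc(OCc3ccccc3)c2c(c1Br)O[C@H](c1ccc(OCc3ccccc3)c(OCc3ccccc3)c1)[C@H](OCc3ccccc3)[C@H]2c1c(OCc3ccccc3)cc(OCc3ccccc3)cc1OC(n1nnc4ccccc41)c1ccc(OCc3ccccc3)c(OCc3ccccc3)c1
F6 | step 8 | deca-O-benzyl-8-formyl-epicatechin-(4β→8)-catechin | O=Cc1c(OCc3ccccc3)cc(OCc3ccccc3)c2c1O[C@H](c1ccc(OCc3ccccc3)c(OCc3ccccc3)c1)[C@H](OCc3ccccc3)[C@H]2c1c(OCc3ccccc3)cc(OCc3ccccc3)c2c1O[C@H](c1ccc(OCc3ccccc3)c(OCc3ccccc3)c1)[C@@H](OCc3ccccc3)C2
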